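(The data are calculated with made-up constants.)

Violet was my yardstick. The autumn run held her charges, so its side-product curve stood in for hers, and the other flasks differed from her in when their charge went in.

| flask | starting material | partner | remark | time |
|---|---|---|---|---|
| autumn | 0.050 M | 0.075 M | run made earlier |  |
| noon | 0.050 M | 0.037 M | run made earlier |  |
| summer | 0.050 M | 0.056 M | run made earlier |  |
| midnight | 0.10 M | 0.075 M | run made earlier |  |
| teal | 0.050 M | 0.0750 M (in portions, 4, over 1.5 min) | first portion at the start, last at 1.5 min | 2.5 min |
| amber | 0.050 M | 0.0750 M (fed, over 1.5 min) | all else is in the flask from the start; the feed brings no volume worth counting | 2.5 min |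
| violet | 0.050 M | 0.0750 M | everything together at the start | 2.5 min |
| red | 0.050 M (fed, over 1.5 min) | 0.0750 M | all else is in the flask from the start; the feed brings no volume worth counting | 2.5 min |

| run | time / s | side product / % | target / % | starting material / % |
|---|---|---|---|---|
| autumn | 25.0 | 2 | 3 | 62 |
| autumn | 50.0 | 9 | 10 | 42 |
| autumn | 60.0 | 11 | 9 | 42 |
| autumn | 90.0 | 19 | 19 | 31 |
| noon | 30.0 | 0 | 5 | 77 |
| noon | 60.0 | 6 | 5 | 67 |
| noon | 90.0 | 9 | 12 | 60 |
| noon | 120 | 12 | 13 | 57 |
| summer | 10.0 | 3 | 0 | 83 |
| summer | 20.0 | 0 | 2 | 73 |
| summer | 50.0 | 9 | 9 | 55 |
| summer | 120 | 20 | 19 | 41 |
| midnight | 15.0 | 1 | 0 | 73 |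
| midnight | 40.0 | 7 | 7 | 61 |
| midnight | 80.0 | 12 | 14 | 54 |
| midnight | 120 | 17 | 16 | 54 |

(scatter of a reading: 1.5 percentage points)

- the numbers in the tables scatter with a standard deviation of 1.5 percentage points
- a reading or a percentage of target counts all its forms, free or not

- the flask that comes out highest in amount of side product, in percent of the starting material charged, or "all alike" when all lie within 1.5 percentage points (teal / amber / violet / red / all alike)
- side product at the end, in percent of the starting material charged, teal
- side product at the end, in percent of the starting material charged, amber
- side product at the end, in percent of the starting material charged, violet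
- side product at the end, in percent of the starting material charged, red

I reckoned with the mean wait of the charge outside the flask. For a steady feed over 1.5 min this wait is 45.0 s, half the feeding time. I took the same feed delay for teal, with its 4 equal portions spread evenly over that span. My rule, for these charges, was that teal, amber and red read like violet read one delay earlier.

The objection was that such a shift asks the charge to react at the same pace whenever it arrives, so I wanted the loss of starting material to be first order in the fed reagent. The first readings supported this. Up to its first reading, autumn lost starting material 1.98 times as fast as noon, with 2.03 times the partner. Midnight, at 0.10 M of starting material, lost its percentage 1.18 times as fast as autumn.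

Autumn's side product rose from 9% at 50.0 s to 19% at 90.0 s, and that line gave violet 34.0%. But the line ran 60.0 s past the last reading. Was there material for it? It needed 15 percentage points more, while 31.0% stood unaccounted for in the autumn readings at 90.0 s, so I kept it as an estimate. The delay cost 11 points, which put teal, amber and red near 22.7%. That drop exceeded the margin, so I expected violet highest.

The forecast also chose violet, with 29% for violet, below my figure, and 23.5% for teal, 22.5% for amber and 22.5% for red. On teal it reasoned: “Portions have the same mean addition time”.

Violet gave 32.0%, against 22.3% for teal, 22.5% for amber and 22.9% for red, so violet came highest.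

    intermediate B ⇌ intermediate D (K = 1.20, k = 0.0125 s⁻¹)
    crystals ⇌ target, rate k2*(cs2 - [target]) while solid is left; crystals form when [target] > cs2 (solubility = 19.0 mM, k = 6.00 s⁻¹)
    intermediate C → target (k = 0.0244 s⁻¹)
    starting material + partner → intermediate A (k = 0.210 M⁻¹ s⁻¹)
    partner + intermediate A → intermediate B (k = 3.63 M⁻¹ s⁻¹)
    starting material + partner → intermediate C (k = 0.135 M⁻¹ s⁻¹)
    intermediate D → side product (k = 0.592 s⁻¹)

Left ten times as long, violet reached 56.2% and teal 56.1%. I put the delay to teal at 1.5 min, just before its last portion: 45.0 s earlier is 45.0 s on the autumn readings, where interpolation gave 7.60%, and teal stood at 8.47%.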